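Assumption: (+)-genipin, produced in bulk from gardenia geniposide, is taken as the commercial chiral starting material.

Numbering: C1 (acetal C), O2, C3=C4, C5, C6, C7, C8, C9 (ring fusion, bonded to C1), C10 (CH2 on C8), C11 (carbon on C4). β is the face that carries H-9.

## Retrosynthetic overview
1. The target comes from sorting esters on a C1-silyl-protected tetraol: acetates on the primary C10/C11 OH, isovalerates on C7-OH and the C1 lactol O. The tetraol comes from DIBAL reduction of the C4 methyl ester, which is kept until then to deactivate the C3=C4 enol ether.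
2. The C7–O bond and C5=C6 come from a photochemical singlet-oxygen (Schenck) ene reaction on a Δ6-8α-ol, in which H-5β is traded for 7β-O.
3. The C8–O bond (8α) and the Δ6 alkene come from a visible-light, air-driven, selenium-catalysed anti-hydroxylative transposition of the genipin C7=C8 alkene (new method).
4. Genipin supplies all ten skeletal carbons and the C1, C5 and C9 stereocentres. C8 and C7 are set by substrate control.
5. No ring is built. The cis-fused cyclopenta[c]pyran is bought intact and only its oxidation pattern is edited.

## Route

Step 1
Reactants: 1, (+)-genipin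
Product: 3, 10-O-acetyl-1-O-TBS-genipin (1β-OTBS, H-5β, H-9β), formed via 2, 10-O-acetylgenipin (not isolated)
Conditions: AcCl (1.05 equiv), 2,4,6-collidine (5 equiv), CH2Cl2, −78 °C; then TBSOTf (2.6 equiv; the excess covers the reagent lost to collidinium chloride as TBSCl), −78 → 0 °C, same flask
Reagents that add atoms: acetyl chloride CC(=O)Cl; TBSOTf CC(C)(C)[Si](C)(C)OS(=O)(=O)C(F)(F)F
Why: Kinetically selective acylation of the primary allylic OH (AcCl/collidine) is followed by silylation of the remaining lactol OH; genipin exists as the single 1β-lactol (H-1/H-9 trans), so C1 carries over unchanged and no new stereocentre is made.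

Step 2
Reactants: 3, 10-O-acetyl-1-O-TBS-genipin
Product: 4, Δ6-8α-hydroxy-8β-(acetoxymethyl) ester, methyl (1S,4aS,7R,7aS)-7-(acetoxymethyl)-1-(TBSO)-7-hydroxy-1,4a,7,7a-tetrahydrocyclopenta[c]pyran-4-carboxylate (a protected monotropein-type aglycone)
Conditions: (PhSe)2 (10 mol %), 2,4,6-tris(4-methoxyphenyl)pyrylium BF4 (5 mol %), H2O (10 equiv), Na2HPO4 (0.5 equiv), O2 (1 atm), MeCN, 465 nm LED, 23 °C; then cat. Et3N, 1 h (moves any 8-O-acetyl isomer to O10)
Reagents that add atoms: water, O (the oxygen gained in this step; O2 is only the terminal oxidant)
Why: Proposed new method: photo-aerobic selenium-π-acid catalysis with water as the O-nucleophile, relayed by the C10 acetate; the excited pyrylium oxidises (PhSe)2 to a PhSe+ equivalent, which reversibly forms the seleniranium ion on the convex β-face of C7=C8; the tertiary C8 is then opened anti, from the α-face, either by the acetate carbonyl (five-membered acetoxonium, hydrolysed by water) or by water directly, which fixes 8α-OH/8β-CH2OAc; the 7β-selenide is re-oxidised (by the photocatalyst or by H2O2 formed in situ) and departs with a C6–H, the only β-hydrogen because C8 is quaternary, giving the Δ6 alkene and regenerating (PhSe)2; the ester-deactivated C3=C4 does not compete, and the electron-transfer pyrylium dye is a poor 1O2 sensitiser, which suppresses the β-face ene reaction that would give the wrong 8β-epimer; the closest known reaction types are photo-aerobic Se-catalysed allylic esterification/lactonisation and stoichiometric or anodic hydroxyselenenylation–deselenenylation of olefins to transposed allylic alcohols.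

Step 3
Reactants: 4, Δ6-8α-hydroxy-8β-(acetoxymethyl) ester
Product: 6, 7β,8α-diol dienoate, methyl (1S,6S,7R,7aS)-7-(acetoxymethyl)-1-(TBSO)-6,7-dihydroxy-1,6,7,7a-tetrahydrocyclopenta[c]pyran-4-carboxylate, formed via 5, the 7β-hydroperoxide (not isolated)
Conditions: O2, tetraphenylporphyrin (1 mol %), CH2Cl2, 0 °C, 590 nm LED, stopped at about 90 % conversion; then PPh3 (1.2 equiv), 0 °C
Reagents that add atoms: dioxygen O=O (one O is retained)
Why: In this Schenck ene reaction C8 is quaternary, so H-5 is the only allylic hydrogen, and because the ene process is suprafacial the oxygen is delivered to C7 on the H-5 (β) face while the alkene moves to C5=C6, transferring the purchased C5 stereocentre to C7; the s-trans-locked product diene cannot undergo [4+2] addition, the push–pull enol ether is inert, and PPh3 reduces the O–O bond with retention.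

Step 4
Reactants: 6, 7β,8α-diol dienoate
Product: 7, tetraol silyl acetal, (1S,6S,7R,7aS)-1-(TBSO)-4,7-bis(hydroxymethyl)-1,6,7,7a-tetrahydrocyclopenta[c]pyran-6,7-diol
Conditions: DIBAL-H (8 equiv), CH2Cl2, −78 → −30 °C; aq. Rochelle salt; Et3N-deactivated silica
Reagents that add atoms: none
Why: DIBAL 1,2-reduction converts the vinylogous-carbonate ester to the C11 allylic alcohol and also cleaves the relay acetate, while the silyl acetal blocks lactol opening and no stereocentre is touched.

Step 5
Reactants: 7, tetraol silyl acetal
Product: 8, 10,11-di-O-acetate (7β-OH and 8α-OH free, 1β-OTBS)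
Conditions: AcCl (2.2 equiv), 2,4,6-collidine, CH2Cl2, −78 → −40 °C
Reagents that add atoms: acetyl chloride CC(=O)Cl
Why: The low-temperature AcCl/collidine protocol acetylates the two primary alcohols and leaves the hindered secondary C7-OH (next to quaternary C8) and the tertiary C8-OH free.

Step 6
Reactants: 8, 10,11-di-O-acetate
Product: 10, 10-acetoxyvaltrathydrin (target), formed via 9, the 7-O-isovaleryl silyl acetal (not isolated)
Conditions: isovaleric anhydride (6 equiv), Et3N, DMAP (0.2 equiv), CH2Cl2, 0 °C; then TBAF/isovaleric acid (1:1, 1.5 equiv), THF, −30 → 0 °C; pH 7 buffer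
Reagents that add atoms: isovaleric anhydride CC(C)CC(=O)OC(=O)CC(C)C
Why: DMAP-catalysed acylation of C7-OH is followed by fluoride-triggered cleavage of the anomeric silyl ether with in situ capture of the lactolate by the excess anhydride, so the fragile lactol never accumulates; C1 keeps the 1β (H-1/H-9 trans) configuration that is also thermodynamically preferred, the tertiary 8-OH is not acylated, and buffering with isovaleric acid avoids acyl scrambling.

## Compound list
1 | (+)-genipin, methyl (1R,4aS,7aS)-1-hydroxy-7-(hydroxymethyl)-1,4a,5,7a-tetrahydrocyclopenta[c]pyran-4-carboxylate | COC(=O)C1=CO[C@@H](O)[C@H]2[C@@H]1CC=C2CO | starting material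
2 | 10-O-acetylgenipin | COC(=O)C1=CO[C@@H](O)[C@H]2[C@@H]1CC=C2COC(C)=O | intermediate (not isolated)
3 | 10-O-acetyl-1-O-TBS-genipin (1S,4aS,7aS) | COC(=O)C1=CO[C@@H](O[Si](C)(C)C(C)(C)C)[C@H]2[C@@H]1CC=C2COC(C)=O | intermediate
4 | Δ6-8α-hydroxy-10-acetoxy-1β-OTBS methyl ester (1S,4aS,7R,7aS) | COC(=O)C1=CO[C@@H](O[Si](C)(C)C(C)(C)C)[C@H]2[C@@H]1C=C[C@]2(O)COC(C)=O | intermediate
5 | 7β-hydroperoxy-8α-hydroxy-Δ3,5-dienoate (1S,6S,7R,7aS) | COC(=O)C1=CO[C@@H](O[Si](C)(C)C(C)(C)C)[C@H]2C1=C[C@H](OO)[C@]2(O)COC(C)=O | intermediate (not isolated)
6 | 7β,8α-dihydroxy-10-acetoxy-Δ3,5-dienoate (1S,6S,7R,7aS) | COC(=O)C1=CO[C@@H](O[Si](C)(C)C(C)(C)C)[C@H]2C1=C[C@H](O)[C@]2(O)COC(C)=O | intermediate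
7 | 1β-OTBS 7β,8α,10,11-tetraol | OCC1=CO[C@@H](O[Si](C)(C)C(C)(C)C)[C@H]2C1=C[C@H](O)[C@]2(O)CO | intermediate
8 | 1β-OTBS 10,11-diacetate 7β,8α-diol | CC(=O)OCC1=CO[C@@H](O[Si](C)(C)C(C)(C)C)[C@H]2C1=C[C@H](O)[C@]2(O)COC(C)=O | intermediate
9 | 1β-OTBS 7β-O-isovaleryl 10,11-diacetate | CC(=O)OCC1=CO[C@@H](O[Si](C)(C)C(C)(C)C)[C@H]2C1=C[C@H](OC(=O)CC(C)C)[C@]2(O)COC(C)=O | intermediate (not isolated)
10 | 10-acetoxyvaltrathydrin (1S,6S,7R,7aS) | CC(=O)OCC1=CO[C@@H](OC(=O)CC(C)C)[C@H]2C1=C[C@H](OC(=O)CC(C)C)[C@]2(O)COC(C)=O | target

## Totals

Total step count: 6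

Longest linear sequence: 6 steps (fully linear, 1 → 10)

Each step is one flask operation. Steps 1, 3 and 6 are two-stage one-pot sequences, so the route contains 9 chemical transformations in all.

## Three steps most likely to fail

1. **Step 2 (proposed new step).**
   - Risks:
     - Poor turnover with water as the nucleophile.
     - Pseudobase formation from the pyrylium dye in wet, buffered MeCN.
     - Closure of the oxidised trans-β-hydroxyselenide to the 7α,8α-epoxide instead of elimination.
     - Facial leakage to the 8β-OH epimer.
     - Loss of the TBS group.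
   - Fallback (known chemistry): give up the catalytic photochemical manifold for this bond. Carry out stoichiometric hydroxyselenenylation with N-(phenylseleno)phthalimide, H2O and cat. PPTS, and isolate the 7β-PhSe-8α-ol. Then perform a separate H2O2/pyridine selenoxide syn-elimination, the classical olefin to transposed allylic alcohol sequence. This adds 1 step.

2. **Step 3 (Schenck ene).**
   - Risks:
     - The deactivated 1,2-disubstituted alkene reacts slowly.
     - The 8α-OH can draw 1O2 to the unproductive face.
     - The trisubstituted C5=C6 of the product may be over-oxidised by abstraction of H-9.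
   - Fallback: replace the ene reaction with epoxide isomerisation. Silylate the 8-OH and epoxidise with DMDO on the convex face to give the 6β,7β-epoxide. Then treat with TMSOTf/2,6-lutidine followed by DBU. Triflate opens the less hindered C6 from the α-face, and anti E2 elimination with H-5β gives the 7β-O-silyl C5=C6 diene. This adds 2 steps, and the silyl groups are removed with the others.

3. **Step 6 (C1 desilylative acylation).**
   - Risks:
     - The liberated lactolate of the electron-rich dienol ether may ring-open or aromatise (baldrinal-type decay) faster than it is acylated.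
     - Fluoride may attack the allylic esters.
   - Fallback: change the order of events. Oxidise the C11-OH of 7 with MnO2 to the 4-formyl compound, whose push–pull lactol is as stable as genipin. Desilylate it and install the C10 acetate and the C1/C7 isovalerates on this robust lactol. Finish with a Luche reduction of the aldehyde and acetylation of C11. This adds about 3 steps.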